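**Plan**
- Retrosynthesis: the two phenol MOM ethers are cut last. The C4 methylene of the chroman is traced back to a C4 ketone, a temporary activating group. The C2–C1′ bond between the chroman (ring C) and the aryl ring B is then cut, giving 7-(methoxymethoxy)chromone and a fully substituted ring-B boronic acid.
- The boronic acid is cut at C–B (from C–Br), at the aryl–prenyl bond (ortho-metalation between OMOM and Br) and at the dimethylpyran ring D (aryl propargyl ether), back to 4-bromo-2-hydroxybenzaldehyde.
- Forward: ring D is annulated first, then prenyl and boron are installed. Rings A and C arrive preformed as the flat chromone. A rhodium-catalysed asymmetric 1,4-arylation joins the halves, then the C4 oxygen is reduced away and the MOM groups are removed.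
- Enabling feature: the C2=C3 double bond of the γ-pyrone ring C is a vinylogous ester with the C4 carbonyl. The prochiral sp2 carbon C2 therefore accepts an aryl–rhodium nucleophile, and the flat, weakly aromatic pyranone becomes the stereogenic dihydropyran ring of the flavan.
- Stereochemistry: the only stereocenter, C2 (R), is set by the chiral bisphosphine on rhodium in that step and is not touched afterwards.

Key step: step 8

Assumption: the sense of induction of (R)-MeO-F12-BIPHEP, (R)-(6,6′-dimethoxybiphenyl-2,2′-diyl)bis[bis(3,4,5-trifluorophenyl)phosphane], on the chromone is taken to follow that of (R)-configured biaryl bisphosphines on cyclic enones, which corresponds to 2R here; if it does not, the (S)-ligand is used in the same step.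

**Route**

Step 1
Reactants: 1 4-bromo-2-hydroxybenzaldehyde
Product: 2 4-bromo-2-(methoxymethoxy)benzaldehyde
Conditions: MOMCl, i-Pr2NEt, CH2Cl2, 0 °C → rt
Reagents that add atoms: chloromethyl methyl ether (MOMCl), COCCl
Why: Williamson-type O-alkylation of the acidic salicylaldehyde phenol with the reactive α-chloro ether should be clean, and the MOM ether later serves as the ortho-directing group.

Step 2
Reactants: 2 4-bromo-2-(methoxymethoxy)benzaldehyde
Product: 4 4-bromo-2-(methoxymethoxy)phenol, via aryl formate 3 (not isolated)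
Conditions: mCPBA, CH2Cl2, rt; then K2CO3 (cat.), MeOH, rt
Reagents that add atoms: meta-chloroperoxybenzoic acid (mCPBA), OOC(=O)c1cccc(Cl)c1
Why: In this Baeyer–Villiger (Dakin-type) oxidation the ortho-alkoxyaryl group should migrate in the Criegee intermediate to give the formate, whose methanolysis frees the hydroxyl para to bromine, so the two catechol oxygens are differentiated.

Step 3
Reactants: 4 4-bromo-2-(methoxymethoxy)phenol; 5 3-chloro-3-methylbut-1-yne
Product: 6 4-bromo-2-(methoxymethoxy)-1-[(2-methylbut-3-yn-2-yl)oxy]benzene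
Conditions: DBU, CuCl2·2H2O (cat.), MeCN, 0 °C → rt
Reagents that add atoms: none
Why: Copper-catalysed O-propargylation of a phenol with a tertiary propargylic chloride, through a copper acetylide that ionises and is captured by the phenoxide, should give the tertiary aryl ether that a plain SN2 reaction cannot.

Step 4
Reactants: 6 4-bromo-2-(methoxymethoxy)-1-[(2-methylbut-3-yn-2-yl)oxy]benzene
Product: 7 6-bromo-8-(methoxymethoxy)-2,2-dimethyl-2H-chromene
Conditions: N,N-diethylaniline, 180 °C
Reagents that add atoms: none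
Why: A thermal aromatic propargyl Claisen rearrangement to the only free ortho carbon (the other bears OMOM), followed by a 1,5-hydrogen shift and oxa-6π electrocyclization, should close the 2,2-dimethylpyran ring D.

Step 5
Reactants: 7 6-bromo-8-(methoxymethoxy)-2,2-dimethyl-2H-chromene; 8 1-bromo-3-methylbut-2-ene (prenyl bromide)
Product: 11 6-bromo-8-(methoxymethoxy)-2,2-dimethyl-7-(3-methylbut-2-en-1-yl)-2H-chromene, via aryllithium 9 (not isolated), via arylcopper 10 (not isolated)
Conditions: LiN(i-Pr)2 (LDA), THF, −78 °C; CuBr·SMe2, −78 °C; then 8, −78 → 0 °C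
Reagents that add atoms: none
Why: Directed ortho-metalation with the amide base (no Br–Li exchange) should remove the C7 proton, the only one flanked by both OMOM and Br, and transmetalation to copper prevents loss of LiBr and steers allylic substitution to the unhindered primary terminus of prenyl bromide.

Step 6
Reactants: 11 6-bromo-8-(methoxymethoxy)-2,2-dimethyl-7-(3-methylbut-2-en-1-yl)-2H-chromene
Product: 14 [8-(methoxymethoxy)-2,2-dimethyl-7-(3-methylbut-2-en-1-yl)-2H-chromen-6-yl]boronic acid, via aryllithium 12 (not isolated), via lithium triisopropoxyborate 13 (not isolated)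
Conditions: n-BuLi, THF, −78 °C; B(Oi-Pr)3, −78 °C → rt; then 1 M aq HCl to pH 6, 0 °C
Reagents that add atoms: triisopropyl borate, CC(C)OB(OC(C)C)OC(C)C; water, O
Why: Bromine–lithium exchange at −78 °C is faster than deprotonation of the benzylic–allylic CH2, and trapping with the borate followed by mild hydrolysis should give the boronic acid, which is used promptly because it is electron-rich.

Step 7
Reactants: 15 7-hydroxy-4H-chromen-4-one
Product: 16 7-(methoxymethoxy)-4H-chromen-4-one
Conditions: MOMCl, i-Pr2NEt, DMF, 0 °C → rt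
Reagents that add atoms: chloromethyl methyl ether (MOMCl), COCCl
Why: O-alkylation masks the vinylogous-acid phenol, whose phenoxide would otherwise switch off the enone towards conjugate addition under the basic conditions of step 8.

Step 8
Reactants: 14 [8-(methoxymethoxy)-2,2-dimethyl-7-(3-methylbut-2-en-1-yl)-2H-chromen-6-yl]boronic acid; 16 7-(methoxymethoxy)-4H-chromen-4-one
Product: 17 (2R)-7-(methoxymethoxy)-2-[8-(methoxymethoxy)-2,2-dimethyl-7-(3-methylbut-2-en-1-yl)-2H-chromen-6-yl]-2,3-dihydro-4H-chromen-4-one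
Conditions: [RhCl(C2H4)2]2 (2.5 mol %), (R)-MeO-F12-BIPHEP (5.5 mol %), KOH (0.2 equiv), toluene/H2O 10:1, 30 °C; 14 (2.5 equiv) added in portions
Reagents that add atoms: none
Why: Transmetalation of 14 to a hydroxo–rhodium–bisphosphine complex gives an aryl–rhodium species that adds across the C2=C3 bond of the γ-pyrone ring of 16, and the resulting oxa-π-allyl rhodium enolate is protonated by water to release 17 and regenerate the Rh–OH catalyst. The closest known reaction type is the Hayashi–Miyaura asymmetric 1,4-addition of arylboronic acids to chromones, which gives 2-arylchroman-4-ones. No ring is closed; the step joins the two halves at C2–C1′ and turns the flat pyranone into the dihydropyranone ring C. The C2 stereocenter is set under catalyst control, the chiral biaryl bisphosphine on rhodium selecting the enone face in the aryl-insertion step, with the (R)-ligand chosen to give 2R. The step needs 1,4- over 1,2-addition (inherent to aryl–rhodium), no loss of ee through base-induced retro-oxa-Michael opening to the 2′-hydroxychalcone (limited by substoichiometric KOH, a non-polar organic phase and mild temperature) and coupling faster than protodeboronation of the ortho-substituted acid (hence excess 14 in portions). The prenyl and chromene alkenes of 14 are electron-rich and unactivated and should not compete with the electron-poor enone for insertion.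

Step 9
Reactants: 17 (2R)-7-(methoxymethoxy)-2-[8-(methoxymethoxy)-2,2-dimethyl-7-(3-methylbut-2-en-1-yl)-2H-chromen-6-yl]-2,3-dihydro-4H-chromen-4-one
Product: 18 (2R,4R)-7-(methoxymethoxy)-2-[8-(methoxymethoxy)-2,2-dimethyl-7-(3-methylbut-2-en-1-yl)-2H-chromen-6-yl]-3,4-dihydro-2H-chromen-4-ol
Conditions: NaBH4, MeOH/THF 1:1, 0 °C
Reagents that add atoms: none
Why: Borohydride reduction of the aryl ketone under cold, near-neutral conditions leaves C2 untouched, and axial hydride delivery anti to the pseudo-equatorial C2 aryl group (substrate control) should give mainly the 2,4-cis alcohol, although the C4 configuration is of no consequence because step 10 removes this center.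

Step 10
Reactants: 18 (2R,4R)-7-(methoxymethoxy)-2-[8-(methoxymethoxy)-2,2-dimethyl-7-(3-methylbut-2-en-1-yl)-2H-chromen-6-yl]-3,4-dihydro-2H-chromen-4-ol
Product: 19 6-[(2R)-7-(methoxymethoxy)-3,4-dihydro-2H-chromen-2-yl]-8-(methoxymethoxy)-2,2-dimethyl-7-(3-methylbut-2-en-1-yl)-2H-chromene
Conditions: Et3SiH, BF3·OEt2, CH2Cl2, −78 °C; Et3N then aq NaHCO3 quench
Reagents that add atoms: none
Why: In this ionic hydrogenation the C4 hydroxyl ionises readily to a benzylic cation stabilised by the para C7 oxygen and the ortho ring oxygen, excess silane traps it as C–H, and the low temperature should spare the MOM ethers, the prenyl group and the ring-D alkene while C2 is not involved.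

Step 11
Reactants: 19 6-[(2R)-7-(methoxymethoxy)-3,4-dihydro-2H-chromen-2-yl]-8-(methoxymethoxy)-2,2-dimethyl-7-(3-methylbut-2-en-1-yl)-2H-chromene
Product: 21 (2R)-2-[8-hydroxy-2,2-dimethyl-7-(3-methylbut-2-en-1-yl)-2H-chromen-6-yl]-3,4-dihydro-2H-chromen-7-ol, via bis(trimethylsilyl) ether 20 (not isolated)
Conditions: Me3SiOTf, 2,2′-bipyridyl, MeCN, 0 °C → rt; then H2O, rt
Reagents that add atoms: none
Why: The bipyridyl-buffered silyl triflate should convert both aryl MOM ethers into aryl trimethylsilyl ethers (the methoxymethyl group leaving as an N-(methoxymethyl)bipyridinium salt) which water hydrolyses, so no free Brønsted acid is present to cyclise the ortho-prenylphenol, add to the chromene or ionise the C2 benzylic ether.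

**Compound list**

1 | 4-bromo-2-hydroxybenzaldehyde | O=Cc1ccc(Br)cc1O | starting material
2 | 4-bromo-2-(methoxymethoxy)benzaldehyde | COCOc1cc(Br)ccc1C=O | intermediate
3 | 4-bromo-2-(methoxymethoxy)phenyl formate | COCOc1cc(Br)ccc1OC=O | intermediate
4 | 4-bromo-2-(methoxymethoxy)phenol | COCOc1cc(Br)ccc1O | intermediate
5 | 3-chloro-3-methylbut-1-yne | C#CC(C)(C)Cl | starting material
6 | 4-bromo-2-(methoxymethoxy)-1-[(2-methylbut-3-yn-2-yl)oxy]benzene | C#CC(C)(C)Oc1ccc(Br)cc1OCOC | intermediate
7 | 6-bromo-8-(methoxymethoxy)-2,2-dimethyl-2H-chromene | COCOc1cc(Br)cc2C=CC(C)(C)Oc12 | intermediate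
8 | 1-bromo-3-methylbut-2-ene (prenyl bromide) | CC(C)=CCBr | starting material
9 | [6-bromo-8-(methoxymethoxy)-2,2-dimethyl-2H-chromen-7-yl]lithium | [Li]c1c(Br)cc2C=CC(C)(C)Oc2c1OCOC | intermediate
10 | [6-bromo-8-(methoxymethoxy)-2,2-dimethyl-2H-chromen-7-yl]copper | [Cu]c1c(Br)cc2C=CC(C)(C)Oc2c1OCOC | intermediate
11 | 6-bromo-8-(methoxymethoxy)-2,2-dimethyl-7-(3-methylbut-2-en-1-yl)-2H-chromene | CC(C)=CCc1c(Br)cc2C=CC(C)(C)Oc2c1OCOC | intermediate
12 | [8-(methoxymethoxy)-2,2-dimethyl-7-(3-methylbut-2-en-1-yl)-2H-chromen-6-yl]lithium | [Li]c1cc2C=CC(C)(C)Oc2c(OCOC)c1CC=C(C)C | intermediate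
13 | lithium triisopropoxy[8-(methoxymethoxy)-2,2-dimethyl-7-(3-methylbut-2-en-1-yl)-2H-chromen-6-yl]borate | [Li+].CC(C)O[B-](OC(C)C)(OC(C)C)c1cc2C=CC(C)(C)Oc2c(OCOC)c1CC=C(C)C | intermediate
14 | [8-(methoxymethoxy)-2,2-dimethyl-7-(3-methylbut-2-en-1-yl)-2H-chromen-6-yl]boronic acid | OB(O)c1cc2C=CC(C)(C)Oc2c(OCOC)c1CC=C(C)C | intermediate
15 | 7-hydroxy-4H-chromen-4-one | O=c1ccoc2cc(O)ccc12 | starting material
16 | 7-(methoxymethoxy)-4H-chromen-4-one | COCOc1ccc2c(c1)occc2=O | intermediate
17 | (2R)-7-(methoxymethoxy)-2-[8-(methoxymethoxy)-2,2-dimethyl-7-(3-methylbut-2-en-1-yl)-2H-chromen-6-yl]-2,3-dihydro-4H-chromen-4-one | CC(C)=CCc1c([C@H]2CC(=O)c3ccc(OCOC)cc3O2)cc2C=CC(C)(C)Oc2c1OCOC | intermediate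
18 | (2R,4R)-7-(methoxymethoxy)-2-[8-(methoxymethoxy)-2,2-dimethyl-7-(3-methylbut-2-en-1-yl)-2H-chromen-6-yl]-3,4-dihydro-2H-chromen-4-ol | CC(C)=CCc1c([C@H]2C[C@@H](O)c3ccc(OCOC)cc3O2)cc2C=CC(C)(C)Oc2c1OCOC | intermediate
19 | 6-[(2R)-7-(methoxymethoxy)-3,4-dihydro-2H-chromen-2-yl]-8-(methoxymethoxy)-2,2-dimethyl-7-(3-methylbut-2-en-1-yl)-2H-chromene | CC(C)=CCc1c([C@H]2CCc3ccc(OCOC)cc3O2)cc2C=CC(C)(C)Oc2c1OCOC | intermediate
20 | 6-[(2R)-7-(trimethylsilyloxy)-3,4-dihydro-2H-chromen-2-yl]-2,2-dimethyl-7-(3-methylbut-2-en-1-yl)-8-(trimethylsilyloxy)-2H-chromene | CC(C)=CCc1c([C@H]2CCc3ccc(O[Si](C)(C)C)cc3O2)cc2C=CC(C)(C)Oc2c1O[Si](C)(C)C | intermediate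
21 | (2R)-2-[8-hydroxy-2,2-dimethyl-7-(3-methylbut-2-en-1-yl)-2H-chromen-6-yl]-3,4-dihydro-2H-chromen-7-ol | CC(C)=CCc1c([C@H]2CCc3ccc(O)cc3O2)cc2c(c1O)OC(C)(C)C=C2 | target

**Count**

Total steps: 11. Longest linear sequence: 10 (steps 1–6, then 8–11); step 7 is a one-step side branch.

**Steps most likely to fail**

1. Step 8. The ortho-substituted, electron-rich aryl group may transfer and insert slowly so that protodeboronation wins, and the flavanone may lose enantiomeric purity by reversible ring-opening under the basic medium. Fallback (sets out from 11, returns at 19): the same C2–C1′ bond is made by carbonyl addition and the stereocenter by reagent-controlled reduction. Commercial 7-hydroxy-3,4-dihydro-2H-chromen-2-one would be protected (MOMCl, i-Pr2NEt) as 7-(methoxymethoxy)-3,4-dihydro-2H-chromen-2-one F1. Compound 11 would be converted to aryllithium 12 (n-BuLi, THF, −78 °C) and F1 added at −78 °C so that the lactone is opened once, giving after work-up 3-[2-hydroxy-4-(methoxymethoxy)phenyl]-1-[8-(methoxymethoxy)-2,2-dimethyl-7-(3-methylbut-2-en-1-yl)-2H-chromen-6-yl]propan-1-one F2. Corey–Bakshi–Shibata reduction ((R)-Me-oxazaborolidine, excess BH3·SMe2 to allow for the free phenol) should give (1S)-3-[2-hydroxy-4-(methoxymethoxy)phenyl]-1-[8-(methoxymethoxy)-2,2-dimethyl-7-(3-methylbut-2-en-1-yl)-2H-chromen-6-yl]propan-1-ol F3. Intramolecular Mitsunobu etherification (PPh3, DIAD, THF, 0 °C) would then close ring C by 6-exo-tet displacement with inversion to give 19, which re-enters at step 11; steps 6 to 10 are then not needed.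

2. Step 5. The ortho-bromoaryllithium may lose LiBr (aryne formation) before transmetalation, metalation may be incomplete, or the allyl electrophile may be attacked at its tertiary terminus. Fallback (sets out from 7, returns at 11): the prenyl group is brought in through oxygen and moved to carbon by a sigmatropic shift. The MOM ether of 7 would be cleaved (HCl, MeOH, 40 °C; no prenyl group is present yet) to give 6-bromo-2,2-dimethyl-2H-chromen-8-ol F4. Tsuji–Trost O-alkylation with tert-butyl (2-methylbut-3-en-2-yl) carbonate and Pd(PPh3)4 (THF, 0 °C) should give 6-bromo-2,2-dimethyl-8-[(2-methylbut-3-en-2-yl)oxy]-2H-chromene F5. Aromatic Claisen rearrangement (N,N-diethylaniline, 150 °C) would deliver the allyl unit, with inversion of its termini, to the only free ortho carbon C7 as 6-bromo-2,2-dimethyl-7-(3-methylbut-2-en-1-yl)-2H-chromen-8-ol F6. Re-protection (MOMCl, i-Pr2NEt) gives 11.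

3. Step 10. The C4 cation may eliminate to the 2H-chromene instead of being reduced, or adventitious acid may attack the ring-D alkene, the prenyl group or the MOM ethers. Fallback (sets out from 18, returns at 19): a radical Barton–McCombie deoxygenation replaces the ionic one. Alcohol 18 would be converted (NaH, CS2, then MeI, THF, 0 °C) into O-[(2R,4R)-7-(methoxymethoxy)-2-[8-(methoxymethoxy)-2,2-dimethyl-7-(3-methylbut-2-en-1-yl)-2H-chromen-6-yl]-3,4-dihydro-2H-chromen-4-yl] S-methyl carbonodithioate F7. Treatment with Bu3SnH and AIBN (toluene, 90 °C) should then give 19 through the C4 benzylic radical.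

**Further compounds**

F1 | step 8 | 7-(methoxymethoxy)-3,4-dihydro-2H-chromen-2-one | COCOc1ccc2CCC(=O)Oc2c1
F2 | step 8 | 3-[2-hydroxy-4-(methoxymethoxy)phenyl]-1-[8-(methoxymethoxy)-2,2-dimethyl-7-(3-methylbut-2-en-1-yl)-2H-chromen-6-yl]propan-1-one | CC(C)=CCc1c(C(=O)CCc3ccc(OCOC)cc3O)cc2C=CC(C)(C)Oc2c1OCOC
F3 | step 8 | (1S)-3-[2-hydroxy-4-(methoxymethoxy)phenyl]-1-[8-(methoxymethoxy)-2,2-dimethyl-7-(3-methylbut-2-en-1-yl)-2H-chromen-6-yl]propan-1-ol | CC(C)=CCc1c([C@@H](O)CCc3ccc(OCOC)cc3O)cc2C=CC(C)(C)Oc2c1OCOC
F4 | step 5 | 6-bromo-2,2-dimethyl-2H-chromen-8-ol | Oc1cc(Br)cc2C=CC(C)(C)Oc12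
F5 | step 5 | 6-bromo-2,2-dimethyl-8-[(2-methylbut-3-en-2-yl)oxy]-2H-chromene | C=CC(C)(C)Oc1cc(Br)cc2C=CC(C)(C)Oc12
F6 | step 5 | 6-bromo-2,2-dimethyl-7-(3-methylbut-2-en-1-yl)-2H-chromen-8-ol | CC(C)=CCc1c(Br)cc2C=CC(C)(C)Oc2c1O
F7 | step 10 | O-[(2R,4R)-7-(methoxymethoxy)-2-[8-(methoxymethoxy)-2,2-dimethyl-7-(3-methylbut-2-en-1-yl)-2H-chromen-6-yl]-3,4-dihydro-2H-chromen-4-yl] S-methyl carbonodithioate | CC(C)=CCc1c([C@H]2C[C@@H](OC(=S)SC)c3ccc(OCOC)cc3O2)cc2C=CC(C)(C)Oc2c1OCOC
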